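**Plan**

Numbering: C1 quaternary ring-fusion C(CH3); C2 CH–OAc; C3 CH2; C4 C(OH)(iPr); C5 ring-fusion CH (five-membered ring C1–C5); C6 CH–O-anisoyl; C7 CH2; C8(CH3)/C9 epoxide; C10 CH–OH (seven-membered ring C1, C5–C10); β = face of the C1 methyl.
Retrosynthetic cuts: acetate and epoxide oxygen; C8=C9 (ring-closing metathesis); anisoate; C6–C7 (allylation of a C6 aldehyde); C4–C5 (aldol); then C4–iPr, C2–C3, the C1–C5 arm and C1–C10 in an open chain.
Enabling feature: C4(OH)–C5(H)–C6(O) is an aldol retron once C6 is an aldehyde. O2 and O10 sit on carbons bound to C1, both cis to its methyl; this syn-1,3-diol can be closed to a temporary six-membered silylene ring that holds the C5 and C3 arms equatorial.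
Forward order: chain, silylene ring, five-membered ring (C4–C5), seven-membered ring (C8=C9), epoxide, removal of the silylene ring (step 14), acetate.
Stereochemistry: C10 from an Evans aldol reaction; C1 by Fráter–Seebach alkylation (from C10); C2 by Narasaka–Prasad reduction (from C10); C4/C5 in the templated aldol; C6 by chelation-controlled allylation; C8/C9 by epoxidation anti to the C1 methyl.

Key step: step 9

Remark: read from the SMILES, the target is (1S,2R,4R,5S,6S,8R,9S,10R) in the plan numbering: 2β-OAc, 4β-OH (4α-iPr), 5α-H, 6α-anisoate, 8α,9α-epoxide, 10β-OH. "Daucane" in the names below means this C15 skeleton (bicyclo[5.3.0]decane, CH3 on C1 and C8, isopropyl on C4) numbered as in the plan.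

Step 1
Reactants: 1 (R)-4-benzyl-3-propanoyl-1,3-oxazolidin-2-one; 2 acrolein
Product: 4 (R)-4-benzyl-3-[(2R,3S)-3-hydroxy-2-methylpent-4-enoyl]-1,3-oxazolidin-2-one, via dibutylboron Z-enolate 3 (not isolated)
Conditions: Bu2BOTf, iPr2NEt, CH2Cl2, 0 °C; 2, −78 → 0 °C; NaH2PO4/Na2HPO4 buffer (pH 7), MeOH, H2O2
Reagents that add atoms: none
Why: Evans syn-aldol reaction, in which the Z-boron enolate adds to acrolein through a closed chair transition state and the (R)-benzyl auxiliary fixes the carbinol carbon (later C10) as S; the neighbouring methyl-bearing centre is erased in step 3.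

Step 2
Reactants: 4
Product: 5 methyl (2R,3S)-3-hydroxy-2-methylpent-4-enoate
Conditions: NaOMe, MeOH, 0 °C; aq NH4Cl
Reagents that add atoms: methanol, CO
Why: Methanolysis (transesterification) at the exocyclic imide carbonyl should release the methyl ester and the auxiliary without touching the carbinol centre.

Step 3
Reactants: 5; 6 1-bromo-3-methylbut-2-ene
Product: 8 methyl (2S,3S)-3-hydroxy-2-methyl-2-(3-methylbut-2-en-1-yl)pent-4-enoate, via dilithium alkoxide enolate 7 (not isolated)
Conditions: LiN(iPr)2 (2.3 equiv), THF, −78 → −20 °C; 6, DMPU, −78 → 0 °C; aq NH4Cl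
Reagents that add atoms: none
Why: Fráter–Seebach alkylation, in which the chelated dianion is alkylated on the face anti to the vinyl group of the carbinol carbon; this creates quaternary C1 with its methyl cis and its prenyl arm trans to that vinyl group in the later silylene ring.

Step 4
Reactants: 8; 9 N-methoxy-N-methylacetamide
Product: 10 (4S,5S)-5-hydroxy-N-methoxy-N,4-dimethyl-4-(3-methylbut-2-en-1-yl)-3-oxohept-6-enamide
Conditions: 9, LiN(iPr)2, THF, −78 °C; 8, −78 → 0 °C; AcOH
Reagents that add atoms: none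
Why: Crossed Claisen condensation, in which the ester has no α-hydrogen and can only be the acceptor, and the product is held in the flask as its β-keto amide enolate, which should also suppress retro-aldol cleavage of C1–C10.

Step 5
Reactants: 10
Product: 12 (3R,4R,5S)-3,5-dihydroxy-N-methoxy-N,4-dimethyl-4-(3-methylbut-2-en-1-yl)hept-6-enamide, via diethylboron chelate 11 (not isolated)
Conditions: Et2BOMe, THF/MeOH, −78 °C; NaBH4; AcOH, then MeOH (evaporation)
Reagents that add atoms: none
Why: Narasaka–Prasad reduction, in which external hydride attacks the six-membered boron chelate axially and anti to the axial C1 methyl, so the new C2 carbinol should be syn to the C10 carbinol.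

Step 6
Reactants: 12
Product: 13 2-[(4R,5R,6S)-2,2-di-tert-butyl-6-ethenyl-5-methyl-5-(3-methylbut-2-en-1-yl)-1,3,2-dioxasilinan-4-yl]-N-methoxy-N-methylacetamide
Conditions: tBu2Si(OTf)2, 2,6-lutidine, CH2Cl2, 0 °C; aq NaHCO3
Reagents that add atoms: di-tert-butylsilyl bis(trifluoromethanesulfonate), CC(C)(C)[Si](OS(=O)(=O)C(F)(F)F)(OS(=O)(=O)C(F)(F)F)C(C)(C)C
Why: Silylene protection of a syn-1,3-diol should give the chair dioxasilinane (the temporary ring) with the vinyl group on C10, the amide arm on C2 and the prenyl arm on C1 equatorial and the C1 methyl axial.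

Step 7
Reactants: 13
Product: 14 1-[(4R,5R,6S)-2,2-di-tert-butyl-6-ethenyl-5-methyl-5-(3-methylbut-2-en-1-yl)-1,3,2-dioxasilinan-4-yl]-3-methylbutan-2-one
Conditions: iPrMgCl, THF, 0 °C; aq NH4Cl
Reagents that add atoms: isopropylmagnesium chloride iPrMgCl, CC(C)[Mg]Cl
Why: Weinreb ketone synthesis, in which the chelated tetrahedral ClMg adduct prevents a second addition and collapses to the C4 isopropyl ketone on work-up.

Step 8
Reactants: 14
Product: 16 2-[(4R,5R,6S)-2,2-di-tert-butyl-6-ethenyl-5-methyl-4-(3-methyl-2-oxobutyl)-1,3,2-dioxasilinan-5-yl]acetaldehyde, via secondary ozonide 15 (not isolated)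
Conditions: O3, CH2Cl2, −78 °C (Sudan Red 7B end point); PPh3, −78 → 20 °C
Reagents that add atoms: ozone, [O-][O+]=O
Why: Chemoselective ozonolysis, in which the electron-rich trisubstituted prenyl alkene reacts far faster than the monosubstituted vinyl group that is deactivated by its allylic C–O bond, so titration to the indicator end point should unveil only the C6 aldehyde.

Step 9
Reactants: 16
Product: 18 (4S,4aR,5R,6R,7aR)-2,2-di-tert-butyl-4-ethenyl-6-hydroxy-4a-methyl-6-(propan-2-yl)hexahydrocyclopenta[d][1,3,2]dioxasiline-5-carbaldehyde, via D-proline enamine 17 (not isolated)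
Conditions: D-proline (30 mol%), DMSO, 20 °C
Reagents that add atoms: none
Why: D-Proline condenses with the aldehyde to the E-enamine 17, whose nucleophilic carbon C5 attacks the ketone carbon C4 while the carboxylic acid hydrogen-bonds the ketone oxygen, and hydrolysis of the iminium ion returns the catalyst. The closest known reaction type is the proline-catalysed intramolecular aldol reaction of keto aldehydes and dialdehydes with the aldehyde as donor (enolexo aldolization, a relative of the Hajos–Parrish reaction). The cyclopentane C1–C2–C3–C4–C5 closes in the 5-(enolexo)-exo-trig mode, and because its two arms are equatorial on neighbouring carbons of the chair silylene ring it can only become trans-fused to that ring, which later places H5 trans to the C1 methyl. C5 is set with the formyl group β (cis to the axial C1 methyl, away from the isopropyl group): this should be the more stable epimer and the one the D-catalyst delivers, and the centre stays correctable through the enamine. C4 is set with OH β and isopropyl α by the hydrogen-bonded transition state, which keeps the ketone oxygen next to the enamine carbon, and by the 1,3-clash a β-isopropyl group would have with the axial C1 methyl. The step needs regioselectivity (aldehyde as donor, not the reverse closure C3 to C6) and no dehydration; the hindered isopropyl ketone should form no enamine at a useful rate, and proline, unlike amine/acid salt catalysts, should stop at the β-hydroxy aldehyde.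

Step 10
Reactants: 18
Product: 19 (1S)-1-[(4S,4aR,5S,6R,7aR)-2,2-di-tert-butyl-4-ethenyl-6-hydroxy-4a-methyl-6-(propan-2-yl)hexahydrocyclopenta[d][1,3,2]dioxasilin-5-yl]-3-methylbut-3-en-1-ol
Conditions: CH2=C(CH3)CH2MgCl (2.5 equiv), THF, −78 °C; aq NH4Cl
Reagents that add atoms: 2-methylallylmagnesium chloride CH2=C(CH3)CH2MgCl, CC(=C)C[Mg]Cl
Why: Chelation-controlled Grignard addition, in which the first equivalent forms the C4 alkoxide ROMgCl that binds the aldehyde oxygen in a six-membered chelate and the second adds to its open face (syn to H5, anti to C1), which should give the 1,3-anti diol with C6 as S.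

Step 11
Reactants: 19
Product: 20 (1S)-1-[(4S,4aR,5S,6R,7aR)-2,2-di-tert-butyl-4-ethenyl-6-hydroxy-4a-methyl-6-(propan-2-yl)hexahydrocyclopenta[d][1,3,2]dioxasilin-5-yl]-3-methylbut-3-en-1-yl 4-methoxybenzoate
Conditions: 4-MeOC6H4COCl, DMAP, pyridine, CH2Cl2, 0 → 40 °C; aq NaHCO3
Reagents that add atoms: 4-methoxybenzoyl chloride, COc1ccc(C(Cl)=O)cc1
Why: DMAP-catalysed acylation should be selective for the secondary C6 hydroxyl because the only other free hydroxyl (C4) is tertiary and flanked by the isopropyl group.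

Step 12
Reactants: 20
Product: 21 6α-(4-methoxybenzoyloxy)-2β,10β-(di-tert-butylsilanediyldioxy)-5αH-dauc-8-en-4β-ol
Conditions: second-generation Grubbs catalyst (H2IMes)(PCy3)Cl2Ru=CHPh (5 mol%), toluene, 80 °C
Reagents that add atoms: none
Why: Ring-closing metathesis between the vinyl group on C10 and the 1,1-disubstituted methallyl alkene should close the seven-membered ring as the trisubstituted C8=C9 alkene with loss of ethene, the two arms being held close by the trans-fused cyclopentane and silylene rings.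

Step 13
Reactants: 21
Product: 22 8α,9α-epoxy-6α-(4-methoxybenzoyloxy)-2β,10β-(di-tert-butylsilanediyldioxy)-5αH-daucan-4β-ol
Conditions: mCPBA, NaHCO3, CH2Cl2, 0 °C
Reagents that add atoms: 3-chloroperoxybenzoic acid, OOC(=O)c1cccc(Cl)c1
Why: Prilezhaev epoxidation should occur on the α face of C8=C9, anti to the axial C1 methyl and to the allylic C10–O bond that is locked in the silylene ring, where no free hydroxyl can direct the peracid to the β face.

Step 14
Reactants: 22
Product: 23 8α,9α-epoxy-6α-(4-methoxybenzoyloxy)-5αH-daucane-2β,4β,10β-triol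
Conditions: HF·pyridine, pyridine, THF, 0 °C
Reagents that add atoms: none
Why: Fluoride cleaves both Si–O bonds under buffered, nearly neutral conditions that should leave the epoxide and the ester intact and avoid a base-induced Payne rearrangement of the trans-epoxy alcohol.

Step 15
Reactants: 23
Product: 24 2β-acetoxy-8α,9α-epoxy-6α-(4-methoxybenzoyloxy)-5αH-daucane-4β,10β-diol (target CNP0371526.1)
Conditions: Ac2O, pyridine, CH2Cl2, 0 °C
Reagents that add atoms: acetic anhydride, CC(=O)OC(C)=O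
Why: Steric differentiation of the two secondary hydroxyls, since C2–OH has a CH2 neighbour whereas C10–OH lies between quaternary C1 and the epoxide carbon and is deactivated by the adjacent C–O bond, so acetylation without DMAP at low temperature should stop at the C2 monoacetate.

**Compound list**

1 | (R)-4-benzyl-3-propanoyl-1,3-oxazolidin-2-one | CCC(=O)N1[C@H](Cc2ccccc2)COC1=O | starting material
2 | acrolein (prop-2-enal) | C=CC=O | starting material
3 | dibutylboron Z-enolate of 1 | C/C=C(\OB(CCCC)CCCC)N1[C@H](Cc2ccccc2)COC1=O | intermediate (not isolated)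
4 | (R)-4-benzyl-3-[(2R,3S)-3-hydroxy-2-methylpent-4-enoyl]-1,3-oxazolidin-2-one | C=C[C@H](O)[C@@H](C)C(=O)N1[C@H](Cc2ccccc2)COC1=O | intermediate
5 | methyl (2R,3S)-3-hydroxy-2-methylpent-4-enoate | C=C[C@H](O)[C@@H](C)C(=O)OC | intermediate
6 | 1-bromo-3-methylbut-2-ene (prenyl bromide) | CC(C)=CCBr | starting material
7 | dilithium alkoxide enolate of 5 (C7H10O3Li2) | C=C[C@H](O[Li])/C(C)=C(\O[Li])OC | intermediate (not isolated)
8 | methyl (2S,3S)-3-hydroxy-2-methyl-2-(3-methylbut-2-en-1-yl)pent-4-enoate | C=C[C@H](O)[C@](C)(CC=C(C)C)C(=O)OC | intermediate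
9 | N-methoxy-N-methylacetamide | CC(=O)N(C)OC | starting material
10 | (4S,5S)-5-hydroxy-N-methoxy-N,4-dimethyl-4-(3-methylbut-2-en-1-yl)-3-oxohept-6-enamide | C=C[C@H](O)[C@](C)(CC=C(C)C)C(=O)CC(=O)N(C)OC | intermediate
11 | O-diethylboryl chelate of 10 | C=C[C@H](OB(CC)CC)[C@](C)(CC=C(C)C)C(=O)CC(=O)N(C)OC | intermediate (not isolated)
12 | (3R,4R,5S)-3,5-dihydroxy-N-methoxy-N,4-dimethyl-4-(3-methylbut-2-en-1-yl)hept-6-enamide | C=C[C@H](O)[C@](C)(CC=C(C)C)[C@H](O)CC(=O)N(C)OC | intermediate
13 | 2-[(4R,5R,6S)-2,2-di-tert-butyl-6-ethenyl-5-methyl-5-(3-methylbut-2-en-1-yl)-1,3,2-dioxasilinan-4-yl]-N-methoxy-N-methylacetamide | C=C[C@@H]1O[Si](C(C)(C)C)(C(C)(C)C)O[C@H](CC(=O)N(C)OC)[C@@]1(C)CC=C(C)C | intermediate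
14 | 1-[(4R,5R,6S)-2,2-di-tert-butyl-6-ethenyl-5-methyl-5-(3-methylbut-2-en-1-yl)-1,3,2-dioxasilinan-4-yl]-3-methylbutan-2-one | C=C[C@@H]1O[Si](C(C)(C)C)(C(C)(C)C)O[C@H](CC(=O)C(C)C)[C@@]1(C)CC=C(C)C | intermediate
15 | secondary ozonide (1,2,4-trioxolane) of the prenyl alkene of 14, both epimers at the trioxolane CH | C=C[C@@H]1O[Si](C(C)(C)C)(C(C)(C)C)O[C@H](CC(=O)C(C)C)[C@@]1(C)CC2OOC(C)(C)O2 | intermediate (not isolated)
16 | 2-[(4R,5R,6S)-2,2-di-tert-butyl-6-ethenyl-5-methyl-4-(3-methyl-2-oxobutyl)-1,3,2-dioxasilinan-5-yl]acetaldehyde | C=C[C@@H]1O[Si](C(C)(C)C)(C(C)(C)C)O[C@H](CC(=O)C(C)C)[C@@]1(C)CC=O | intermediate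
17 | E-enamine of aldehyde 16 and D-proline | C=C[C@@H]1O[Si](C(C)(C)C)(C(C)(C)C)O[C@H](CC(=O)C(C)C)[C@@]1(C)/C=C/N2CCC[C@@H]2C(=O)O | intermediate (not isolated)
18 | (4S,4aR,5R,6R,7aR)-2,2-di-tert-butyl-4-ethenyl-6-hydroxy-4a-methyl-6-(propan-2-yl)hexahydrocyclopenta[d][1,3,2]dioxasiline-5-carbaldehyde (1β-CH3, 4β-OH, 5β-CHO in plan numbering) | C=C[C@@H]1O[Si](C(C)(C)C)(C(C)(C)C)O[C@@H]2C[C@@](O)(C(C)C)[C@H](C=O)[C@@]12C | intermediate
19 | (1S)-1-[(4S,4aR,5S,6R,7aR)-2,2-di-tert-butyl-4-ethenyl-6-hydroxy-4a-methyl-6-(propan-2-yl)hexahydrocyclopenta[d][1,3,2]dioxasilin-5-yl]-3-methylbut-3-en-1-ol | C=C[C@@H]1O[Si](C(C)(C)C)(C(C)(C)C)O[C@@H]2C[C@@](O)(C(C)C)[C@H]([C@@H](O)CC(C)=C)[C@@]12C | intermediate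
20 | 4-methoxybenzoate of 19 at the secondary (C6) hydroxyl | C=C[C@@H]1O[Si](C(C)(C)C)(C(C)(C)C)O[C@@H]2C[C@@](O)(C(C)C)[C@H]([C@@H](OC(=O)c3ccc(OC)cc3)CC(C)=C)[C@@]12C | intermediate
21 | 6α-(4-methoxybenzoyloxy)-2β,10β-(di-tert-butylsilanediyldioxy)-5αH-dauc-8-en-4β-ol | COc1ccc(C(=O)O[C@H]2CC(C)=C[C@@H]3O[Si](C(C)(C)C)(C(C)(C)C)O[C@@H]4C[C@@](O)(C(C)C)[C@H]2[C@@]34C)cc1 | intermediate
22 | 8α,9α-epoxy-6α-(4-methoxybenzoyloxy)-2β,10β-(di-tert-butylsilanediyldioxy)-5αH-daucan-4β-ol | COc1ccc(C(=O)O[C@H]2C[C@@]5(C)O[C@H]5[C@@H]3O[Si](C(C)(C)C)(C(C)(C)C)O[C@@H]4C[C@@](O)(C(C)C)[C@H]2[C@@]34C)cc1 | intermediate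
23 | 8α,9α-epoxy-6α-(4-methoxybenzoyloxy)-5αH-daucane-2β,4β,10β-triol | COc1ccc(C(=O)O[C@H]2C[C@@]3(C)O[C@H]3[C@H](O)[C@]3(C)[C@@H]2[C@](O)(C(C)C)C[C@H]3O)cc1 | intermediate
24 | 2β-acetoxy-8α,9α-epoxy-6α-(4-methoxybenzoyloxy)-5αH-daucane-4β,10β-diol (1S,2R,4R,5S,6S,8R,9S,10R) | COc1ccc(C(=O)O[C@H]2C[C@@]3(C)O[C@H]3[C@H](O)[C@]3(C)[C@@H]2[C@](O)(C(C)C)C[C@H]3OC(C)=O)cc1 | target

**Count and risks**

Total step count: 15. Longest linear sequence: 15 steps (1 to 24).

Steps most likely to fail:

Step 9. The ring could close in the reverse sense (enol of the ketone onto the aldehyde, C3 to C6), the aldol could dehydrate, or C5 could fail to equilibrate. The fallback fixes the nucleophilic carbon before the ketone exists and sets out from 13. Chemoselective ozonolysis (O3, CH2Cl2, −78 °C; PPh3) should give 2-[(4R,5R,6S)-2,2-di-tert-butyl-6-ethenyl-5-methyl-5-(2-oxoethyl)-1,3,2-dioxasilinan-4-yl]-N-methoxy-N-methylacetamide F1. iPr3SiOTf/Et3N should convert only the aldehyde into its triisopropylsilyl enol ether F2 (E/Z mixture). iPrMgCl should then give the isopropyl ketone triisopropylsilyl enol ether F3. BF3·OEt2 (CH2Cl2, −78 °C) should close C4–C5 by an intramolecular Mukaiyama aldol reaction; after loss of the silyl group on work-up and equilibration of C5 by a catalytic amine, the route is rejoined at 18.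

Step 15. Regioselectivity between the two secondary hydroxyls could be lost (acetylation at C10 or at both). The fallback distinguishes C10 by its allylic character and sets out from 21. HF·pyridine should give 6α-(4-methoxybenzoyloxy)-5αH-dauc-8-ene-2β,4β,10β-triol F6. MnO2 (CH2Cl2) should oxidise only the allylic C10 hydroxyl to 2β,4β-dihydroxy-6α-(4-methoxybenzoyloxy)-5αH-dauc-8-en-10-one F7. Ac2O/DMAP should then acetylate the only remaining secondary hydroxyl to give 2β-acetoxy-4β-hydroxy-6α-(4-methoxybenzoyloxy)-5αH-dauc-8-en-10-one F8. Nucleophilic epoxidation (t-BuOOH, DBU) anti to the C1 methyl should give 2β-acetoxy-8α,9α-epoxy-4β-hydroxy-6α-(4-methoxybenzoyloxy)-5αH-daucan-10-one F9. Luche reduction (NaBH4, CeCl3·7H2O, MeOH, −78 °C) with hydride entering anti to the C1 methyl should give the 10β-alcohol and rejoin the route at 24.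

Step 4. Acyl substitution at the neopentyl-type ester could stall, or the lithium alkoxide could undergo retro-aldol cleavage on warming. The fallback activates the acyl group by ring strain and sets out from 8. LiOH (THF/H2O) should give (2S,3S)-3-hydroxy-2-methyl-2-(3-methylbut-2-en-1-yl)pent-4-enoic acid F4. TsCl/pyridine (0 °C) should close it, with retention at the carbinol, to the β-lactone (3S,4S)-4-ethenyl-3-methyl-3-(3-methylbut-2-en-1-yl)oxetan-2-one F5. The lithium enolate LiOC(=CH2)N(OMe)Me of 9 (THF, −78 °C) should open the lactone at the acyl carbon and rejoin the route at 10.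

**Further compounds**

F1 | step 9 | 2-[(4R,5R,6S)-2,2-di-tert-butyl-6-ethenyl-5-methyl-5-(2-oxoethyl)-1,3,2-dioxasilinan-4-yl]-N-methoxy-N-methylacetamide | C=C[C@@H]1O[Si](C(C)(C)C)(C(C)(C)C)O[C@H](CC(=O)N(C)OC)[C@@]1(C)CC=O
F2 | step 9 | triisopropylsilyl enol ether of F1 (E/Z mixture) | C=C[C@@H]1O[Si](C(C)(C)C)(C(C)(C)C)O[C@H](CC(=O)N(C)OC)[C@@]1(C)C=CO[Si](C(C)C)(C(C)C)C(C)C
F3 | step 9 | triisopropylsilyl enol ether of 16 (E/Z mixture) | C=C[C@@H]1O[Si](C(C)(C)C)(C(C)(C)C)O[C@H](CC(=O)C(C)C)[C@@]1(C)C=CO[Si](C(C)C)(C(C)C)C(C)C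
F4 | step 4 | (2S,3S)-3-hydroxy-2-methyl-2-(3-methylbut-2-en-1-yl)pent-4-enoic acid | C=C[C@H](O)[C@](C)(CC=C(C)C)C(=O)O
F5 | step 4 | (3S,4S)-4-ethenyl-3-methyl-3-(3-methylbut-2-en-1-yl)oxetan-2-one | C=C[C@@H]1OC(=O)[C@@]1(C)CC=C(C)C
F6 | step 15 | 6α-(4-methoxybenzoyloxy)-5αH-dauc-8-ene-2β,4β,10β-triol | COc1ccc(C(=O)O[C@H]2CC(C)=C[C@H](O)[C@]3(C)[C@@H]2[C@](O)(C(C)C)C[C@H]3O)cc1
F7 | step 15 | 2β,4β-dihydroxy-6α-(4-methoxybenzoyloxy)-5αH-dauc-8-en-10-one | COc1ccc(C(=O)O[C@H]2CC(C)=CC(=O)[C@]3(C)[C@@H]2[C@](O)(C(C)C)C[C@H]3O)cc1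
F8 | step 15 | 2β-acetoxy-4β-hydroxy-6α-(4-methoxybenzoyloxy)-5αH-dauc-8-en-10-one | COc1ccc(C(=O)O[C@H]2CC(C)=CC(=O)[C@]3(C)[C@@H]2[C@](O)(C(C)C)C[C@H]3OC(C)=O)cc1
F9 | step 15 | 2β-acetoxy-8α,9α-epoxy-4β-hydroxy-6α-(4-methoxybenzoyloxy)-5αH-daucan-10-one | COc1ccc(C(=O)O[C@H]2C[C@@]3(C)O[C@H]3C(=O)[C@]3(C)[C@@H]2[C@](O)(C(C)C)C[C@H]3OC(C)=O)cc1
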